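Remark: atom and ring labels follow flavanone numbering (O1, C2, C3, C4, C4a, C5–C8, C8a; ring A is the benzo ring, ring B the trimethoxyphenyl ring, ring C the pyranone) and are also used for the open-chain intermediates.

## Structural features

The target 12 is a flavanone: a benzene ring (ring A, C4a to C8a) fused to a dihydropyran-4-one (ring C: O1, C2, C3, C4, C4a, C8a), with a 3,4,5-trimethoxyphenyl group (ring B) joined to C2 by a single bond. Ring A carries methoxy groups at C5 and C7, which together with O1 make it a phloroglucinol-type arene that is very nucleophilic at the free positions C6 and C8. C2 is the only stereocenter, it has the S configuration and no stereogenic neighbour, so its configuration must come entirely from a reagent or from a chiral building block. C2 is fragile in two ways: it is β to the C4 ketone, so that enolization at C3 can expel the O1 phenoxide and open ring C to a 2'-hydroxychalcone that recloses without stereocontrol, and it is a benzylic ether carbon that can ionize with help from ring B. The five methyl ethers are robust and need not be told apart, so the only oxygen that requires temporary protection is the ring A oxygen that becomes O1. The carbon skeleton is simple, two aryl halves joined through the three-carbon unit C2–C3–C4, and the real difficulty lies in setting C2 as S and keeping it S while the ketone is unmasked. The key step exploits the 1,3-relationship between the C4 carbonyl and the oxygen on C2 across the C3 methylene: C3–C4 is the bond that a C4 acyl anion forms when it opens a terminal aryl oxirane at its CH2 carbon, and the oxygen set free on C2 is then the handle for closing ring C.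

## Logic of the disconnections

12 ⇒ 11. No skeletal bond is cut; the C4 carbonyl is exchanged for the cyclic dithioketal carbon of 11. The acyl-anion logic of the key step delivers C4 in this masked form anyway, and while C4 is masked C3 cannot enolize, so ring C cannot open and C2 cannot racemize. The gain is a late intermediate without a β-alkoxy ketone. The forward step must unmask under near-neutral conditions, quickly, and with selectivity for sulfur over ring A.

11 ⇒ 10. The O1–C2 bond is cut. It is the only ring C bond that ends at a heteroatom and at the stereocenter, and it can be made by a stereospecific displacement at C2. The gain is an open chain in which C2 is a free secondary carbinol and O1 a free phenol. The forward step must proceed with clean inversion, so 10 has to be the R carbinol, and ionization at the benzylic carbon must be avoided.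

10 ⇒ 9. Only the O–acetal bond at the ring A oxygen is cut. This oxygen must be masked while a carbanion is made next to it. The mask chosen is an acetal that tolerates organolithium reagents, can chelate lithium, cannot migrate from oxygen to carbon, and is cleaved by fluoride. The forward step must use no acid, because the carbinol of 9 is benzylic and ring A would capture any electrophile.

9 ⇒ 4 + 7 (key disconnection). The C3–C4 bond is cut between the masked acyl carbon and the CH2 group. This divides the molecule into two aryl halves of similar size, removes the only C–C bond that is not present in commercial materials, and places the stereocenter in a small building block, 7, where it is easy to set. The forward step must deprotonate 4 at the carbon between the sulfur atoms, and the anion must attack only the CH2 carbon of 7, leaving the benzylic C–O bond and its configuration intact.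

4 ⇒ 3 ⇒ 1 + 2. The O–acetal bond and then the two C–S bonds are cut. Both are standard heteroatom bonds and lead to 2 and to a commercial aldehyde, 1, that already has the full oxygenation pattern of ring A. The order matters in the forward direction: the Lewis acid needed for thioacetalization is tolerated by the free phenol of 1 but not by the acetal, so the C–S bonds are made first.

7 ⇒ 6 ⇒ 5. The oxirane C–O bond at the CH2 carbon is cut to give 6, and the carbinol C–H bond of 6 is traced to the prochiral commercial ketone 5. The single stereocenter of the route is thus set by catalyst-controlled hydride addition to a flat carbonyl group. The demand is the right catalyst enantiomer: 6 must be S, which is the same spatial arrangement as S in 7 and R in 9 and 10, and becomes S in 11 and 12 after one inversion.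

## Other disconnections considered

Alternative 1: Ring A is built, not bought, by cutting the C4a–C5 bond.
- **Forward key step:** a Claisen (Dieckmann-type) condensation of the open-chain triketo ester A1, methyl (8E)-3,5,7-trioxo-9-(3,4,5-trimethoxyphenyl)non-8-enoate. The methylene between two ketone groups is enolized and attacks the ester carbonyl, and the six-membered ring aromatizes to the trihydroxychalcone A2.
- **In its favour:** it follows the biosynthesis, forms ring A and attaches the cinnamoyl chain in one operation, and needs neither sulfur reagents nor an organolithium. On reagent safety it would be the better plan.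
- **Against it here:** the 2,4,6-trioxygenated ring A is commercial, so the key step solves a problem the target does not pose. A1 is a reactive tetracarbonyl chain that is hard to prepare and can also close by aldol or lactonization modes. A2 then needs two of its three phenols methylated selectively to reach A3, (2E)-1-(2-hydroxy-4,6-dimethoxyphenyl)-3-(3,4,5-trimethoxyphenyl)prop-2-en-1-one. Most importantly, C2 is still flat in A3: closure of A3 to 12 is an oxa-Michael addition that needs a separate enantioselective catalyst and forms the product under conditions that can reopen it.
- **Comparison:** structurally the alternative spends its key step on ring A, whereas the chosen plan spends it on the C2–C3–C4 unit where the stereochemical problem sits. Mechanistically both are carbanion–carbonyl chemistry, but the chosen plan fixes C2 by a ketone reduction and one SN2 inversion, each with a predictable outcome, whereas the alternative leaves C2 to an equilibrium-prone conjugate addition. In step count the chalcone line would be the equal or the better of the chosen plan, since A3 is also accessible by a simple aldol condensation of aromatic building blocks, and it needs no protecting groups. It loses only on control of configuration.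

Alternative 2: Ring A is again assembled, by cutting C8a–C4a, C5–C6 and C8–C8a.
- **Forward key step:** a Danheiser benzannulation. On heating, 3-methoxycyclobut-2-en-1-one A4 undergoes four-electron electrocyclic ring opening, and the resulting ketene unit adds across the triple bond of the 1-methoxyalkyne A5, which already contains C2, C3, C4 and ring B. A second four-electron opening, a six-electron electrocyclization and tautomerization then close ring A as the phenol A6.
- **In its favour:** the regiochemistry is dictated by the mechanism. The oxygen that becomes O1 emerges as the only free phenol without protection or deprotection, which is better than the chosen plan's two steps on that oxygen. C4 arrives at the alcohol level, so no thioketal and no thiol are needed. The later O1–C2 closure with inversion is the same as in the chosen plan (equal).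
- **Against it here:** ring A is commercially available with the right substituents. A5 is an acid- and heat-sensitive ynol ether with two different silyl ethers and the R carbinol center, so its preparation needs its own asymmetric step and several operations, and A4 must be prepared as well. The benzannulation runs hot, and A6 is an ortho-hydroxybenzylic silyl ether on a very electron-rich ring, which invites thermal 1,4-elimination. Four operations remain after the key step: selective removal of the triethylsilyl group, ring closure, removal of the second silyl group, and oxidation at C4.
- **Comparison:** mechanistically the pericyclic cascade has fewer chemoselectivity issues in the bond-forming event than a hindered carbanion opening an oxirane. Structurally it does not touch the real difficulty, since C2 has to be set beforehand in A5 just as it is set in 7. In step economy it is clearly longer than the seven steps of the chosen plan.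

Alternative 3: No skeletal bond is cut; the C2–H and C3–H bonds are.
- **Forward key step:** enantioselective hydrogenation of the flavone A7, 5,7-dimethoxy-2-(3,4,5-trimethoxyphenyl)-4H-chromen-4-one, over the catalyst formed from Ru(cod)(2-methylallyl)2, a chiral imidazolinium salt and base. Hydrogen is delivered to one face of C2=C3 and the C4 carbonyl is reduced as well, which should give the cis flavan-4-ol A8 with 2S,4S configuration. Oxidation of the C4 carbinol then leads to 12.
- **In its favour:** A7 is a flat, stable compound available by one or two classical condensations or by purchase. The whole route would be three to four steps, without protecting groups, thiols or organolithium reagents, and the stereocenter is set catalytically at the end. In step and atom economy this alternative is better than the chosen plan.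
- **Against it here:** everything rests on one catalyst–substrate match. A7 carries a methoxy group at C5 next to the carbonyl and a trisubstituted ring B, so neither the rate nor the level of induction can be predicted with the confidence that a ketone reduction plus SN2 inversion allows. Pressurized hydrogen and an air-sensitive catalyst made in the flask are required. The over-reduction at C4 costs a reoxidation step on a molecule whose C2 is again next to an enolizable ketone.
- **Comparison:** structurally both plans leave rings A and B to commercial materials, and the alternative uses an existing ring C where the chosen plan must close it. Mechanistically the alternative sets C2 by facial discrimination at a trisubstituted enone double bond, the chosen plan by transfer of configuration from 7. If the hydrogenation performs on this substrate, the alternative is the shorter route. The chosen plan is longer, but each of its stereochemical events is of a type with a dependable outcome.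

Key step: step 4

## Route

Step 1
Reactants: 1 2-hydroxy-4,6-dimethoxybenzaldehyde; 2 propane-1,3-dithiol
Product: 3 2-(1,3-dithian-2-yl)-3,5-dimethoxyphenol
Conditions: BF3·OEt2 (0.5 equiv), CH2Cl2, 0 °C → rt
Reagents that add atoms: none
Why: Lewis-acid-catalysed thioacetalization: BF3 activates the aldehyde, the hemithioacetal ionizes to a thionium ion that the donor ring stabilizes, and the second thiol closes the six-membered 1,3-dithiane. The free phenol and the methyl ethers are inert to BF3·OEt2 at this temperature.

Step 2
Reactants: 3 2-(1,3-dithian-2-yl)-3,5-dimethoxyphenol
Product: 4 2-(2,4-dimethoxy-6-{[2-(trimethylsilyl)ethoxy]methoxy}phenyl)-1,3-dithiane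
Conditions: SEMCl (1.3 equiv), i-Pr2NEt (2 equiv), CH2Cl2, 0 °C → rt
Reagents that add atoms: 2-(trimethylsilyl)ethoxymethyl chloride (SEMCl), C[Si](C)(C)CCOCCl
Why: Base-mediated O-alkylation of the phenol by an alkoxymethyl chloride (acetal protection). The SEM acetal is preferred to a methoxymethyl ether because it avoids chloromethyl methyl ether and leaves with fluoride, so no acid later meets the benzylic carbinol or the electron-rich ring; like any alkoxymethyl ether it survives butyllithium, can chelate lithium, and cannot migrate from oxygen to the carbanion as a silyl ether could.

Step 3
Reactants: 5 2-bromo-1-(3,4,5-trimethoxyphenyl)ethan-1-one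
Product: 7 (2S)-2-(3,4,5-trimethoxyphenyl)oxirane, via S bromohydrin 6 (not isolated)
Conditions: (S)-2-methyl-CBS-oxazaborolidine (10 mol %), BH3·SMe2 (0.7 equiv), THF, 0 °C; MeOH; then 2 M aq NaOH, rt
Reagents that add atoms: none
Why: Corey–Bakshi–Shibata reduction followed by intramolecular Williamson closure: the ketone binds the catalyst–borane complex with the aryl group as the large substituent, the facial sense that gives R 1-arylethanols, which is named S here because CH2Br outranks aryl. NaOH then lets the alkoxide displace bromide at CH2 without touching the stereocenter, so S in 6 becomes S in 7. The oxazaborolidine–borane system is chosen over a formate transfer hydrogenation because formate and amines readily displace the bromide of a phenacyl bromide.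

Step 4
Reactants: 4 2-(2,4-dimethoxy-6-{[2-(trimethylsilyl)ethoxy]methoxy}phenyl)-1,3-dithiane; 7 (2S)-2-(3,4,5-trimethoxyphenyl)oxirane
Product: 9 (1R)-2-[2-(2,4-dimethoxy-6-{[2-(trimethylsilyl)ethoxy]methoxy}phenyl)-1,3-dithian-2-yl]-1-(3,4,5-trimethoxyphenyl)ethan-1-ol, via lithiated dithiane 8 (not isolated)
Conditions: n-BuLi (1.05 equiv), THF, −78 → −20 °C; then 7 (1.2 equiv), −78 °C → rt; aq NH4Cl
Reagents that add atoms: none
Why: This is a Corey–Seebach reaction, the alkylation of a 2-aryl-2-lithio-1,3-dithiane by a terminal epoxide. Butyllithium removes the C–H flanked by two sulfur atoms and the aryl ring, the most acidic site and one that lithium chelation by the acetal oxygen favours kinetically, to give 8, a masked C4 acyl anion. 8 attacks the CH2 carbon of 7 in an SN2 ring opening driven by release of ring strain, forming the C3–C4 bond and the lithium alkoxide on C2. No ring is closed and no stereocenter is created. The benzylic C–O bond of 7 is not broken, so its spatial arrangement is carried over unchanged, and the descriptor changes from S to R only because the CH2 group, now bound to carbon and no longer to oxygen, falls below the aryl group in priority. The step needs regioselectivity between the two oxirane carbons, which the bulk of the tertiary carbanion with its two ortho substituents and the absence of any Lewis acid should secure. It also needs lithiation at the dithiane carbon and not at the ring C–H bonds next to the acetal oxygen, which low temperature and one equivalent of base should secure. Because the carbanion is hindered and soft, warming to room temperature is planned for the alkylation.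

Step 5
Reactants: 9 (1R)-2-[2-(2,4-dimethoxy-6-{[2-(trimethylsilyl)ethoxy]methoxy}phenyl)-1,3-dithian-2-yl]-1-(3,4,5-trimethoxyphenyl)ethan-1-ol
Product: 10 2-{2-[(2R)-2-hydroxy-2-(3,4,5-trimethoxyphenyl)ethyl]-1,3-dithian-2-yl}-3,5-dimethoxyphenol
Conditions: Bu4NF (4 equiv), H2NCH2CH2NH2 (3 equiv), DMF, 60 °C; aq NH4Cl
Reagents that add atoms: none
Why: Fluoride-induced fragmentation of the SEM acetal: fluoride attacks silicon, ethene and formaldehyde are expelled and the phenoxide is released without acid, which should leave the dithiane and the ionizable benzylic carbinol untouched. Ethylenediamine binds the formaldehyde before the electron-rich phenoxide ring can.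

Step 6
Reactants: 10 2-{2-[(2R)-2-hydroxy-2-(3,4,5-trimethoxyphenyl)ethyl]-1,3-dithian-2-yl}-3,5-dimethoxyphenol
Product: 11 (2S)-5,7-dimethoxy-2-(3,4,5-trimethoxyphenyl)-2,3-dihydrospiro[chromene-4,2'-[1,3]dithiane]
Conditions: PPh3 (1.5 equiv), DIAD (1.5 equiv), THF, 0 °C → rt
Reagents that add atoms: none
Why: Intramolecular Mitsunobu etherification (6-exo-tet): the secondary carbinol is activated as its oxyphosphonium ion and displaced by the phenoxide in an SN2 reaction with inversion, which turns the R carbinol into the 2S ether. With C4 still a dithiane there is no enolizable ketone, so neither elimination toward a chalcone nor reopening of ring C can erode C2, and the geminal sulfur substituents should favour the closure.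

Step 7
Reactants: 11 (2S)-5,7-dimethoxy-2-(3,4,5-trimethoxyphenyl)-2,3-dihydrospiro[chromene-4,2'-[1,3]dithiane]
Product: 12 (2S)-5,7-dimethoxy-2-(3,4,5-trimethoxyphenyl)-2,3-dihydro-4H-chromen-4-one
Conditions: I2 (1.5 equiv), NaHCO3 (5 equiv), acetone/H2O, 0 °C
Reagents that add atoms: water, O
Why: Oxidative hydrolysis of the thioketal: iodine turns one sulfur into a leaving group, the C–S bond ionizes to a thionium ion strongly stabilized by ring A, water adds and the second sulfur leaves as the cyclic disulfide. The NaHCO3 buffer, 0 °C and a short reaction time should be too mild for enolization at C3, so ring C stays closed and C2 stays S; the easy ionization next to ring A makes a mercury salt unnecessary.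

## Compound list

1 | 2-hydroxy-4,6-dimethoxybenzaldehyde | COc1cc(O)c(C=O)c(OC)c1 | starting material
2 | propane-1,3-dithiol | SCCCS | starting material
3 | 2-(1,3-dithian-2-yl)-3,5-dimethoxyphenol | COc1cc(O)c(C2SCCCS2)c(OC)c1 | intermediate
4 | 2-(2,4-dimethoxy-6-{[2-(trimethylsilyl)ethoxy]methoxy}phenyl)-1,3-dithiane | C[Si](C)(C)CCOCOc1cc(OC)cc(OC)c1C1SCCCS1 | intermediate
5 | 2-bromo-1-(3,4,5-trimethoxyphenyl)ethan-1-one | COc1cc(C(=O)CBr)cc(OC)c1OC | starting material
6 | (1S)-2-bromo-1-(3,4,5-trimethoxyphenyl)ethan-1-ol | COc1cc([C@H](O)CBr)cc(OC)c1OC | intermediate
7 | (2S)-2-(3,4,5-trimethoxyphenyl)oxirane | COc1cc([C@H]2CO2)cc(OC)c1OC | intermediate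
8 | [2-(2,4-dimethoxy-6-{[2-(trimethylsilyl)ethoxy]methoxy}phenyl)-1,3-dithian-2-yl]lithium | C[Si](C)(C)CCOCOc1cc(OC)cc(OC)c1C1([Li])SCCCS1 | intermediate
9 | (1R)-2-[2-(2,4-dimethoxy-6-{[2-(trimethylsilyl)ethoxy]methoxy}phenyl)-1,3-dithian-2-yl]-1-(3,4,5-trimethoxyphenyl)ethan-1-ol | C[Si](C)(C)CCOCOc1cc(OC)cc(OC)c1C1(C[C@@H](O)c2cc(OC)c(OC)c(OC)c2)SCCCS1 | intermediate
10 | 2-{2-[(2R)-2-hydroxy-2-(3,4,5-trimethoxyphenyl)ethyl]-1,3-dithian-2-yl}-3,5-dimethoxyphenol | COc1cc(O)c(C2(C[C@@H](O)c3cc(OC)c(OC)c(OC)c3)SCCCS2)c(OC)c1 | intermediate
11 | (2S)-5,7-dimethoxy-2-(3,4,5-trimethoxyphenyl)-2,3-dihydrospiro[chromene-4,2'-[1,3]dithiane] | COc1cc(OC)c2c(c1)O[C@H](c1cc(OC)c(OC)c(OC)c1)CC21SCCCS1 | intermediate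
12 | (2S)-5,7-dimethoxy-2-(3,4,5-trimethoxyphenyl)-2,3-dihydro-4H-chromen-4-one | COc1cc(OC)c2c(c1)O[C@H](c1cc(OC)c(OC)c(OC)c1)CC2=O | target

## Step count and least certain steps

Total step count: 7. Longest linear sequence: 6 steps (steps 1, 2, 4, 5, 6, 7, starting from 1); the branch from 5 to 7 is one step.

**Step 4 (key step).** The most likely failure is slow, incomplete alkylation, because the carbanion of 8 is tertiary and flanked by two ortho substituents. The longer it remains unreacted, the more it can act as a base toward the benzylic C–H of 7 (isomerization of the oxirane) or attack the benzylic carbon. Fallback, setting out from 6 and 4 and returning at 10: the strained-ring electrophile is replaced by a primary bromide whose benzylic carbon cannot be attacked. Step 3 is stopped before the NaOH treatment and 6 is isolated and silylated (TBSCl, imidazole, DMF) to [(1S)-2-bromo-1-(3,4,5-trimethoxyphenyl)ethoxy](tert-butyl)dimethylsilane F1. 8, made from 4 as in step 4, is then alkylated by F1 (THF, DMPU, −78 → 0 °C) in an ordinary SN2 displacement of bromide. This should give the doubly protected tert-butyl{(1R)-2-[2-(2,4-dimethoxy-6-{[2-(trimethylsilyl)ethoxy]methoxy}phenyl)-1,3-dithian-2-yl]-1-(3,4,5-trimethoxyphenyl)ethoxy}dimethylsilane F2, with the stereocenter again untouched. The fluoride treatment of step 5 removes both protecting groups and delivers 10.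

**Step 6.** The most likely failure is loss of stereochemical fidelity. The oxyphosphonium ion sits on a benzylic carbon whose cation ring B can stabilize, so partial ionization before the hindered phenoxide arrives would leak the R configuration into both enantiomers of 11; elimination toward the styrene is the second risk. Fallback, setting out from 12 of lowered enantiomeric purity (as delivered by steps 6 and 7) and returning at 12: configurational purity is restored by kinetic resolution after the closure. Transfer hydrogenation with RuCl(p-cymene)[(R,R)-TsDPEN] in the acidic 5:2 HCO2H/Et3N mixture, stopped at partial conversion, should reduce the C4 carbonyl in the sense that gives 4R benzylic alcohols. Since the ring favours the cis arrangement of the 2-aryl and 4-hydroxyl groups, the unwanted 2R ketone is the matched substrate and should be consumed as (2R,4R)-5,7-dimethoxy-2-(3,4,5-trimethoxyphenyl)-3,4-dihydro-2H-chromen-4-ol F4. This more polar alcohol is removed by chromatography and 12 is recovered. Kinetic resolution of flavanones by transfer hydrogenation is known chemistry.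

**Step 5.** The most likely failure is sluggish cleavage, since aryl SEM ethers need heat, together with capture of the released formaldehyde by the very electron-rich phenoxide ring if the scavenger is too slow. Fallback, setting out from 3 and 7 and returning at 10: the protecting group is left out altogether. 3 is treated with two equivalents of n-BuLi (THF, −78 → 0 °C). The first equivalent gives the lithium phenoxide, which serves as its own protecting group, and the second gives the carbanion, lithium 2-(2-lithio-1,3-dithian-2-yl)-3,5-dimethoxyphenolate F3 (not isolated). F3 opens 7 as in step 4 and gives 10 directly on NH4Cl work-up. This is the dianion variant of dithiane alkylation used for substrates with a free hydroxyl group. It is kept in reserve only because a second lithiation next to a phenoxide on this electron-rich ring is slower and less predictable; if it serves, steps 2 and 5 fall away.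

**Step 7.** The most likely failure is electrophilic iodination of ring A at C6 or C8 competing with attack at sulfur, because a ring with three oxygen donors is itself a good nucleophile. A second risk is base-induced opening of ring C once the ketone is free. Fallback, setting out from 11 and returning at 12: sulfur is activated by oxygen transfer, not by a halogen electrophile. NaIO4 (MeOH/H2O, 0 °C), which does not attack aryl ethers, should oxidize one sulfur to the monosulfoxide (2S)-5,7-dimethoxy-2-(3,4,5-trimethoxyphenyl)-2,3-dihydrospiro[chromene-4,2'-[1,3]dithiane] 1'-oxide F5, a mixture of stereoisomers at sulfur and C4. Brief treatment with dilute HCl in THF at room temperature then ionizes the C–S(O) bond, water adds and 12 is released together with the cyclic disulfide. Both operations are known for 1,3-dithianes of ketones.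

## Further compounds

F1 | step 4 | [(1S)-2-bromo-1-(3,4,5-trimethoxyphenyl)ethoxy](tert-butyl)dimethylsilane | COc1cc([C@H](O[Si](C)(C)C(C)(C)C)CBr)cc(OC)c1OC
F2 | step 4 | tert-butyl{(1R)-2-[2-(2,4-dimethoxy-6-{[2-(trimethylsilyl)ethoxy]methoxy}phenyl)-1,3-dithian-2-yl]-1-(3,4,5-trimethoxyphenyl)ethoxy}dimethylsilane | C[Si](C)(C)CCOCOc1cc(OC)cc(OC)c1C1(C[C@@H](O[Si](C)(C)C(C)(C)C)c2cc(OC)c(OC)c(OC)c2)SCCCS1
F3 | step 5 | lithium 2-(2-lithio-1,3-dithian-2-yl)-3,5-dimethoxyphenolate | COc1cc(O[Li])c(C2([Li])SCCCS2)c(OC)c1
F4 | step 6 | (2R,4R)-5,7-dimethoxy-2-(3,4,5-trimethoxyphenyl)-3,4-dihydro-2H-chromen-4-ol | COc1cc(OC)c2c(c1)O[C@@H](c1cc(OC)c(OC)c(OC)c1)C[C@H]2O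
F5 | step 7 | (2S)-5,7-dimethoxy-2-(3,4,5-trimethoxyphenyl)-2,3-dihydrospiro[chromene-4,2'-[1,3]dithiane] 1'-oxide (either configuration at sulfur and C4) | COc1cc(OC)c2c(c1)O[C@H](c1cc(OC)c(OC)c(OC)c1)CC21SCCCS1=O
A1 | alternative 1 | methyl (8E)-3,5,7-trioxo-9-(3,4,5-trimethoxyphenyl)non-8-enoate | COC(=O)CC(=O)CC(=O)CC(=O)/C=C/c1cc(OC)c(OC)c(OC)c1
A2 | alternative 1 | (2E)-1-(2,4,6-trihydroxyphenyl)-3-(3,4,5-trimethoxyphenyl)prop-2-en-1-one | O=C(/C=C/c1cc(OC)c(OC)c(OC)c1)c1c(O)cc(O)cc1O
A3 | alternative 1 | (2E)-1-(2-hydroxy-4,6-dimethoxyphenyl)-3-(3,4,5-trimethoxyphenyl)prop-2-en-1-one | COc1cc(O)c(C(=O)/C=C/c2cc(OC)c(OC)c(OC)c2)c(OC)c1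
A4 | alternative 2 | 3-methoxycyclobut-2-en-1-one | COC1=CC(=O)C1
A5 | alternative 2 | (5R)-3-(tert-butyldimethylsilyloxy)-1-methoxy-5-(triethylsilyloxy)-5-(3,4,5-trimethoxyphenyl)pent-1-yne (either configuration at C3) | COC#CC(O[Si](C)(C)C(C)(C)C)C[C@@H](O[Si](CC)(CC)CC)c1cc(OC)c(OC)c(OC)c1
A6 | alternative 2 | 2-[(3R)-1-(tert-butyldimethylsilyloxy)-3-(triethylsilyloxy)-3-(3,4,5-trimethoxyphenyl)propyl]-3,5-dimethoxyphenol | COc1cc(O)c(C(O[Si](C)(C)C(C)(C)C)C[C@@H](O[Si](CC)(CC)CC)c2cc(OC)c(OC)c(OC)c2)c(OC)c1
A7 | alternative 3 | 5,7-dimethoxy-2-(3,4,5-trimethoxyphenyl)-4H-chromen-4-one | COc1cc(OC)c2c(c1)oc(-c1cc(OC)c(OC)c(OC)c1)cc2=O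
A8 | alternative 3 | (2S,4S)-5,7-dimethoxy-2-(3,4,5-trimethoxyphenyl)-3,4-dihydro-2H-chromen-4-ol | COc1cc(OC)c2c(c1)O[C@H](c1cc(OC)c(OC)c(OC)c1)C[C@@H]2O
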